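## Retrosynthetic overview

1. The target comes from a fully MOM/trityl-protected benzodioxane by one acid step. The three benzene rings are bought, and the 1,4-dioxane ring is the only ring made and is made last.
2. The dioxane ring is closed at the O1–C8a bond by intramolecular Pd-catalysed aryl C–O coupling of a benzylic alcohol onto an ortho-bromoaryl ether, so no bond at a stereocentre is touched.
3. The C2–C3 bond comes from an Evans syn aldol between the boron enolate of an N-(aryloxyacetyl)-(R)-4-benzyloxazolidinone and MOM-protected syringaldehyde. This sets both stereocentres (syn = threo = trans in the ring).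
4. The aryloxyacetyl imide comes from a bromostilbene phenol, methyl bromoacetate and the auxiliary.
5. The bromostilbene comes from a Horner–Wadsworth–Emmons reaction of an aldehyde made from 5-bromovanillin with a phosphonate made from methyl 3,5-dihydroxybenzoate.

Assumption: with the numbering O1, C2 (aryl), C3 (CH2OH), O4, C5 (OH), C7 (styryl), the SMILES reads as the (2S,3S)-trans isomer with an (E)-alkene.

Short forms: MOM = CH2OCH3; Tr = CPh3; "stilben-4-yl" names follow stilbene numbering (bromo ring unprimed).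

## Route

Step 1
Reactants: 1 5-bromovanillin
Product: 2 3-bromo-4,5-dihydroxybenzaldehyde
Conditions: AlCl3 (1.1 equiv), pyridine (4.4 equiv), CH2Cl2, reflux, 24 h; then 2 M HCl
Reagents that add atoms: none
Why: Lewis-acid aryl methyl ether cleavage, in which AlCl3 chelates the ortho-hydroxy/methoxy pair so that pyridine removes the methyl group by SN2 while the aldehyde and the bromide stay untouched.

Step 2
Reactants: 2 3-bromo-4,5-dihydroxybenzaldehyde
Product: 3 4-(allyloxy)-3-bromo-5-hydroxybenzaldehyde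
Conditions: allyl bromide (1.1 equiv), NaHCO3 (1.5 equiv), DMF, 40 °C, 24 h
Reagents that add atoms: allyl bromide, C=CCBr
Why: Regioselective Williamson etherification, because only the 4-OH (para to CHO, ortho to Br) is acidic enough for NaHCO3, so the single phenoxide formed is allylated at O-4.

Step 3
Reactants: 3 4-(allyloxy)-3-bromo-5-hydroxybenzaldehyde
Product: 4 4-(allyloxy)-3-bromo-5-(methoxymethoxy)benzaldehyde
Conditions: MOMCl (1.5 equiv), i-Pr2NEt (2 equiv), CH2Cl2, 0 °C to rt
Reagents that add atoms: chloromethyl methyl ether (MOMCl), COCCl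
Why: MOM protection (O-alkylation with an oxocarbenium-type chloride) of the one remaining phenol under a mild amine base that leaves the aldehyde, allyl ether and bromide alone.

Step 4
Reactants: 5 methyl 3,5-dihydroxybenzoate
Product: 6 methyl 3,5-bis(methoxymethoxy)benzoate
Conditions: MOMCl (3 equiv), i-Pr2NEt (4 equiv), CH2Cl2, 0 °C to rt
Reagents that add atoms: chloromethyl methyl ether (MOMCl), COCCl
Why: Double MOM protection of two equivalent phenols gives base- and hydride-stable acetals that come off with acid at the end.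

Step 5
Reactants: 6 methyl 3,5-bis(methoxymethoxy)benzoate
Product: 7 [3,5-bis(methoxymethoxy)phenyl]methanol
Conditions: LiAlH4, THF, 0 °C; H2O quench
Reagents that add atoms: none
Why: Hydride reduction of the ester to the benzylic alcohol, with MOM acetals inert to LiAlH4.

Step 6
Reactants: 7 [3,5-bis(methoxymethoxy)phenyl]methanol
Product: 8 1-(bromomethyl)-3,5-bis(methoxymethoxy)benzene
Conditions: CBr4 (1.2 equiv), PPh3 (1.25 equiv), CH2Cl2, 0 °C
Reagents that add atoms: carbon tetrabromide, BrC(Br)(Br)Br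
Why: Appel reaction, a neutral SN2 bromination through the alkoxyphosphonium salt that avoids the acid which would strip the MOM groups.

Step 7
Reactants: 8 1-(bromomethyl)-3,5-bis(methoxymethoxy)benzene
Product: 9 diethyl [3,5-bis(methoxymethoxy)benzyl]phosphonate
Conditions: P(OEt)3 (neat, 3 equiv), 130 °C, 4 h
Reagents that add atoms: triethyl phosphite, CCOP(OCC)OCC
Why: Michaelis–Arbuzov reaction, which is dependable for primary benzylic bromides and is driven by loss of volatile bromoethane.

Step 8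
Reactants: 9 diethyl [3,5-bis(methoxymethoxy)benzyl]phosphonate; 4 4-(allyloxy)-3-bromo-5-(methoxymethoxy)benzaldehyde
Product: 11 (E)-4-(allyloxy)-3-bromo-3',5,5'-tris(methoxymethoxy)stilbene, via potassium phosphonate carbanion 10 (not isolated)
Conditions: 9 (1.15 equiv), KOtBu (1.1 equiv), THF, 0 °C, 20 min; then 4, 0 °C to rt
Reagents that add atoms: potassium tert-butoxide, CC(C)(C)[O-].[K+] (its potassium sits only in 10, nothing of it stays in 11)
Why: Horner–Wadsworth–Emmons olefination, in which reversible addition of a benzylic phosphonate carbanion to an aromatic aldehyde funnels to the (E)-stilbene, and the base is fully consumed by the slight excess of 9 so the allyl ether is not isomerised.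

Step 9
Reactants: 11 (E)-4-(allyloxy)-3-bromo-3',5,5'-tris(methoxymethoxy)stilbene
Product: 12 (E)-3-bromo-4-hydroxy-3',5,5'-tris(methoxymethoxy)stilbene
Conditions: Pd(PPh3)4 (5 mol %), morpholine (5 equiv), THF, rt
Reagents that add atoms: none
Why: Tsuji–Trost-type deallylation, in which zerovalent palladium ionises the allyl aryl ether at room temperature far faster than it inserts into the electron-rich C–Br bond, and morpholine traps the π-allyl unit.

Step 10
Reactants: 12 (E)-3-bromo-4-hydroxy-3',5,5'-tris(methoxymethoxy)stilbene; 13 methyl bromoacetate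
Product: 14 methyl 2-{[(E)-3-bromo-3',5,5'-tris(methoxymethoxy)stilben-4-yl]oxy}acetate
Conditions: K2CO3 (1.5 equiv), DMF, rt, 12 h
Reagents that add atoms: none
Why: Williamson ether synthesis with a very reactive α-bromo ester on the only free hydroxyl group, so there is no regiochemical question despite the two ortho substituents.

Step 11
Reactants: 14 methyl 2-{[(E)-3-bromo-3',5,5'-tris(methoxymethoxy)stilben-4-yl]oxy}acetate
Product: 16 2-{[(E)-3-bromo-3',5,5'-tris(methoxymethoxy)stilben-4-yl]oxy}acetic acid, via lithium carboxylate 15 (not isolated)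
Conditions: LiOH·H2O (2 equiv), THF/MeOH/H2O, 0 °C to rt; then cold 1 M HCl to pH 3, immediate extraction
Reagents that add atoms: lithium hydroxide, [Li+].[OH-]
Why: Saponification of an activated aryloxyacetate is fast under conditions to which MOM ethers, the bromide and the stilbene are inert, and the brief cold acidification does not cleave aryl MOM ethers.

Step 12
Reactants: 16 2-{[(E)-3-bromo-3',5,5'-tris(methoxymethoxy)stilben-4-yl]oxy}acetic acid; 17 (R)-4-benzyl-2-oxazolidinone
Product: 19 (R)-4-benzyl-3-(2-{[(E)-3-bromo-3',5,5'-tris(methoxymethoxy)stilben-4-yl]oxy}acetyl)oxazolidin-2-one, via mixed pivalic anhydride 18 (not isolated)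
Conditions: PivCl (1.05 equiv), Et3N (2.5 equiv), THF, −20 °C, 1 h; then LiCl (1.1 equiv), 17, −20 °C to rt
Reagents that add atoms: pivaloyl chloride, CC(C)(C)C(=O)Cl (its acyl group sits only in 18 and leaves again as pivalate)
Why: Mixed-anhydride N-acylation, in which the LiCl-activated oxazolidinone attacks the unhindered aryloxyacetyl carbonyl and no HCl is generated that could harm the MOM groups.

Step 13
Reactants: 20 syringaldehyde
Product: 21 3,5-dimethoxy-4-(methoxymethoxy)benzaldehyde
Conditions: MOMCl (1.5 equiv), i-Pr2NEt (2 equiv), CH2Cl2, 0 °C to rt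
Reagents that add atoms: chloromethyl methyl ether (MOMCl), COCCl
Why: MOM protection of the acidic para-phenol removes the proton that would quench the enolate and keeps the aldehyde electrophilic.

Step 14
Reactants: 19 (R)-4-benzyl-3-(2-{[(E)-3-bromo-3',5,5'-tris(methoxymethoxy)stilben-4-yl]oxy}acetyl)oxazolidin-2-one; 21 3,5-dimethoxy-4-(methoxymethoxy)benzaldehyde
Product: 24 (R)-4-benzyl-3-[(2R,3S)-2-{[(E)-3-bromo-3',5,5'-tris(methoxymethoxy)stilben-4-yl]oxy}-3-[3,5-dimethoxy-4-(methoxymethoxy)phenyl]-3-hydroxypropanoyl]oxazolidin-2-one, via (Z)-dibutylboron enolate 22 (not isolated), via dibutylboron aldolate 23 (not isolated)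
Conditions: Bu2BOTf (1.2 equiv), Et3N (1.4 equiv), CH2Cl2, −78 to 0 °C, 1 h; 21 (1.2 equiv), −78 °C to 0 °C; then pH 7 buffer, MeOH, 30% H2O2, 0 °C
Reagents that add atoms: dibutylboron triflate, CCCCB(CCCC)OS(=O)(=O)C(F)(F)F (its Bu2B group sits only in 22 and 23 and is taken off in the work-up)
Why: Evans syn aldol, in which soft enolisation gives the (Z)-boron enolate that reacts through a closed Zimmerman–Traxler chair on the face away from the benzyl group of the (R)-auxiliary, making the C2–C3 bond and setting both stereocentres as (2R,3S)-syn.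

Step 15
Reactants: 24 the syn-aldol imide
Product: 25 (1S,2S)-2-{[(E)-3-bromo-3',5,5'-tris(methoxymethoxy)stilben-4-yl]oxy}-1-[3,5-dimethoxy-4-(methoxymethoxy)phenyl]propane-1,3-diol
Conditions: NaBH4 (4 equiv), THF/H2O 4:1, 0 °C to rt
Reagents that add atoms: none
Why: Reductive cleavage of the auxiliary at the more electrophilic exocyclic imide carbonyl breaks no bond at a stereocentre (the aryloxy carbon changes from R to S only because CH2OH ranks below the carbinol carbon) and spares the bromide, stilbene and MOM groups.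

Step 16
Reactants: 25 the (1S,2S)-diol
Product: 26 (1S,2S)-2-{[(E)-3-bromo-3',5,5'-tris(methoxymethoxy)stilben-4-yl]oxy}-1-[3,5-dimethoxy-4-(methoxymethoxy)phenyl]-3-(trityloxy)propan-1-ol
Conditions: TrCl (1.3 equiv), Et3N (2 equiv), DMAP (0.1 equiv), CH2Cl2, rt, 16 h
Reagents that add atoms: trityl chloride, ClC(c1ccccc1)(c1ccccc1)c1ccccc1
Why: Sterically selective tritylation takes only the primary alcohol, and unlike a silyl or acyl group a trityl ether cannot migrate to the neighbouring alkoxide in the next step.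

Step 17
Reactants: 26 the trityl-protected bromo alcohol
Product: 27 (2S,3S)-7-{(E)-2-[3,5-bis(methoxymethoxy)phenyl]ethenyl}-2-[3,5-dimethoxy-4-(methoxymethoxy)phenyl]-5-(methoxymethoxy)-3-(trityloxymethyl)-2,3-dihydro-1,4-benzodioxine
Conditions: Pd(OAc)2 (5 mol %), 2-(di-tert-butylphosphino)-1,1'-binaphthyl (6 mol %), Cs2CO3 (1.5 equiv), toluene, 80 °C
Reagents that add atoms: none
Why: Intramolecular Buchwald-type C–O coupling (oxidative addition into C–Br, alkoxide binding, reductive elimination from a bulky electron-rich phosphine complex) forms O1–C8a at the arene, so C2 and C3 keep their configuration and the syn (threo) array becomes the trans-2,3-disubstituted dioxane.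

Step 18
Reactants: 27 the protected benzodioxane
Product: 28 (2S,3S)-7-[(E)-2-(3,5-dihydroxyphenyl)ethenyl]-2-(4-hydroxy-3,5-dimethoxyphenyl)-3-(hydroxymethyl)-2,3-dihydro-1,4-benzodioxin-5-ol (target)
Conditions: HCl in MeOH (1.25 M)/THF 1:1, 0 °C to 35 °C, argon, dark
Reagents that add atoms: none
Why: Acid-catalysed transacetalisation of the four aryl MOM ethers and SN1 methanolysis of the trityl ether, with formaldehyde held as dimethoxymethane away from the resorcinol ring, C3 unable to epimerise, and any reversible C2–O1 ionisation reclosing to the more stable trans isomer.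

## Compound list

1 | 5-bromovanillin (3-bromo-4-hydroxy-5-methoxybenzaldehyde) | COc1cc(C=O)cc(Br)c1O | starting material
2 | 3-bromo-4,5-dihydroxybenzaldehyde | O=Cc1cc(O)c(O)c(Br)c1 | intermediate
3 | 4-(allyloxy)-3-bromo-5-hydroxybenzaldehyde | O=Cc1cc(O)c(OCC=C)c(Br)c1 | intermediate
4 | 4-(allyloxy)-3-bromo-5-(methoxymethoxy)benzaldehyde | O=Cc1cc(OCOC)c(OCC=C)c(Br)c1 | intermediate
5 | methyl 3,5-dihydroxybenzoate | COC(=O)c1cc(O)cc(O)c1 | starting material
6 | methyl 3,5-bis(methoxymethoxy)benzoate | COC(=O)c1cc(OCOC)cc(OCOC)c1 | intermediate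
7 | [3,5-bis(methoxymethoxy)phenyl]methanol | OCc1cc(OCOC)cc(OCOC)c1 | intermediate
8 | 1-(bromomethyl)-3,5-bis(methoxymethoxy)benzene | BrCc1cc(OCOC)cc(OCOC)c1 | intermediate
9 | diethyl [3,5-bis(methoxymethoxy)benzyl]phosphonate | CCOP(=O)(Cc1cc(OCOC)cc(OCOC)c1)OCC | intermediate
10 | potassium carbanion of phosphonate 9 (not isolated) | CCOP(=O)(OCC)[CH-]c1cc(OCOC)cc(OCOC)c1.[K+] | intermediate
11 | (E)-4-(allyloxy)-3-bromo-3',5,5'-tris(methoxymethoxy)stilbene | C=CCOc1c(Br)cc(/C=C/c2cc(OCOC)cc(OCOC)c2)cc1OCOC | intermediate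
12 | (E)-3-bromo-4-hydroxy-3',5,5'-tris(methoxymethoxy)stilbene | Oc1c(Br)cc(/C=C/c2cc(OCOC)cc(OCOC)c2)cc1OCOC | intermediate
13 | methyl bromoacetate | COC(=O)CBr | starting material
14 | methyl 2-{[(E)-3-bromo-3',5,5'-tris(methoxymethoxy)stilben-4-yl]oxy}acetate | COC(=O)COc1c(Br)cc(/C=C/c2cc(OCOC)cc(OCOC)c2)cc1OCOC | intermediate
15 | lithium 2-{[(E)-3-bromo-3',5,5'-tris(methoxymethoxy)stilben-4-yl]oxy}acetate (not isolated) | [Li+].[O-]C(=O)COc1c(Br)cc(/C=C/c2cc(OCOC)cc(OCOC)c2)cc1OCOC | intermediate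
16 | 2-{[(E)-3-bromo-3',5,5'-tris(methoxymethoxy)stilben-4-yl]oxy}acetic acid | OC(=O)COc1c(Br)cc(/C=C/c2cc(OCOC)cc(OCOC)c2)cc1OCOC | intermediate
17 | (R)-4-benzyl-2-oxazolidinone | O=C1N[C@H](Cc2ccccc2)CO1 | starting material
18 | mixed anhydride of acid 16 and pivalic acid (not isolated) | CC(C)(C)C(=O)OC(=O)COc1c(Br)cc(/C=C/c2cc(OCOC)cc(OCOC)c2)cc1OCOC | intermediate
19 | (R)-4-benzyl-3-(2-{[(E)-3-bromo-3',5,5'-tris(methoxymethoxy)stilben-4-yl]oxy}acetyl)oxazolidin-2-one | O=C(COc1c(Br)cc(/C=C/c2cc(OCOC)cc(OCOC)c2)cc1OCOC)N1[C@H](Cc2ccccc2)COC1=O | intermediate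
20 | syringaldehyde (4-hydroxy-3,5-dimethoxybenzaldehyde) | COc1cc(C=O)cc(OC)c1O | starting material
21 | 3,5-dimethoxy-4-(methoxymethoxy)benzaldehyde | COCOc1c(OC)cc(C=O)cc1OC | intermediate
22 | (Z)-dibutylboron enolate of imide 19 (not isolated) | CCCCB(CCCC)O/C(=C\Oc1c(Br)cc(/C=C/c2cc(OCOC)cc(OCOC)c2)cc1OCOC)N1[C@H](Cc2ccccc2)COC1=O | intermediate
23 | dibutylboron aldolate of 24 (not isolated) | COCOc1c(OC)cc(cc1OC)[C@H](OB(CCCC)CCCC)[C@@H](Oc1c(Br)cc(/C=C/c2cc(OCOC)cc(OCOC)c2)cc1OCOC)C(=O)N1[C@H](Cc2ccccc2)COC1=O | intermediate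
24 | (R)-4-benzyl-3-[(2R,3S)-2-(stilben-4-yloxy)-3-aryl-3-hydroxypropanoyl]oxazolidin-2-one (syn aldol, full name in step 14) | COCOc1c(OC)cc(cc1OC)[C@H](O)[C@@H](Oc1c(Br)cc(/C=C/c2cc(OCOC)cc(OCOC)c2)cc1OCOC)C(=O)N1[C@H](Cc2ccccc2)COC1=O | intermediate
25 | (1S,2S)-2-{[(E)-3-bromo-3',5,5'-tris(methoxymethoxy)stilben-4-yl]oxy}-1-[3,5-dimethoxy-4-(methoxymethoxy)phenyl]propane-1,3-diol | COCOc1c(OC)cc(cc1OC)[C@H](O)[C@H](CO)Oc1c(Br)cc(/C=C/c2cc(OCOC)cc(OCOC)c2)cc1OCOC | intermediate
26 | (1S,2S)-2-{[(E)-3-bromo-3',5,5'-tris(methoxymethoxy)stilben-4-yl]oxy}-1-[3,5-dimethoxy-4-(methoxymethoxy)phenyl]-3-(trityloxy)propan-1-ol | COCOc1c(OC)cc(cc1OC)[C@H](O)[C@H](COC(c1ccccc1)(c1ccccc1)c1ccccc1)Oc1c(Br)cc(/C=C/c2cc(OCOC)cc(OCOC)c2)cc1OCOC | intermediate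
27 | (2S,3S)-7-{(E)-2-[3,5-bis(methoxymethoxy)phenyl]ethenyl}-2-[3,5-dimethoxy-4-(methoxymethoxy)phenyl]-5-(methoxymethoxy)-3-(trityloxymethyl)-2,3-dihydro-1,4-benzodioxine | COCOc1c(OC)cc(cc1OC)[C@@H]1Oc2cc(/C=C/c3cc(OCOC)cc(OCOC)c3)cc(OCOC)c2O[C@H]1COC(c1ccccc1)(c1ccccc1)c1ccccc1 | intermediate
28 | (2S,3S)-7-[(E)-2-(3,5-dihydroxyphenyl)ethenyl]-2-(4-hydroxy-3,5-dimethoxyphenyl)-3-(hydroxymethyl)-2,3-dihydro-1,4-benzodioxin-5-ol | COc1cc([C@@H]2Oc3cc(/C=C/c4cc(O)cc(O)c4)cc(O)c3O[C@H]2CO)cc(OC)c1O | target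

## Step count and risks

Total step count: 18.

Longest linear sequence: 14 steps (4, 5, 6, 7, 8, 9, 10, 11, 12, 14, 15, 16, 17, 18), starting from methyl 3,5-dihydroxybenzoate.

### Steps most likely to fail

**Step 17 (aryl C–O ring closure).**
- The palladium alkoxide of the hindered benzylic alcohol may undergo β-hydride elimination, giving the ketone plus the debrominated arene.
- The fallback sets out from 26 and comes back to the route at 28. It closes the ring at the benzylic carbon instead of at the arene.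
- Miyaura borylation of 26 (B2pin2, Pd(dppf)Cl2, KOAc, dioxane, 90 °C) gives the aryl pinacol boronate F1.
- NaBO3·4H2O in THF/H2O oxidises this to the ortho-hydroxy aryl ether F2.
- Methanolic HCl (as in step 18, 40 °C) then removes the four MOM groups and the trityl group and ionises the electron-rich benzylic alcohol.
- The resulting cation (a protonated para-quinone methide) is captured by either of the two now equivalent ortho phenols.
- Because this C2–O1 bond forms reversibly next to the untouched (S)-C3 centre, the diequatorial trans isomer accumulates and 28 is reached directly, without passing through 27.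

**Step 14 (boron aldol).**
- The bulky 2,6-disubstituted aryloxy imide, or loss of MOM groups to the boron Lewis acid, may lower conversion or selectivity.
- The fallback sets out from 14 and 21 and comes back at 25. The carbon–carbon bond is still made by an aldol addition, but the stereocentres are set afterwards by a catalyst rather than by an auxiliary.
- Ester 14 is deprotonated with LDA (THF, −78 °C) and added to 21 to give the racemic syn/anti β-hydroxy ester mixture F3.
- Dess–Martin periodinane (CH2Cl2, NaHCO3) gives the configurationally labile α-aryloxy β-keto ester F4.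
- Asymmetric transfer hydrogenation with dynamic kinetic resolution (RuCl(p-cymene)[(R,R)-TsDPEN], HCO2H/Et3N 5:2, CH2Cl2, 30 °C) gives the syn-(2R,3S) β-hydroxy ester F5.
- LiBH4 (THF, 0 °C) reduces the ester to diol 25.

**Step 2 (regioselective mono-allylation).**
- Bis-allylation or slow reaction of the weakly nucleophilic, flanked 4-phenoxide may spoil the yield.
- The fallback sets out from 2 and comes back at 4. It reverses the order of the two O-alkylations by working through the dianion.
- Compound 2 is treated with NaH (2.1 equiv) in DMF at 0 °C and then MOMCl (1.0 equiv).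
- Reaction occurs at the more basic, non-conjugated 5-phenoxide and gives 3-bromo-4-hydroxy-5-(methoxymethoxy)benzaldehyde F6.
- The single remaining phenol of F6 is then allylated without any selectivity issue (allyl bromide, K2CO3, DMF, rt) to give 4.

## Further compounds

F1 | step 17 | (1S,2S)-1-[3,5-dimethoxy-4-(methoxymethoxy)phenyl]-2-{[(E)-3',5,5'-tris(methoxymethoxy)-3-(4,4,5,5-tetramethyl-1,3,2-dioxaborolan-2-yl)stilben-4-yl]oxy}-3-(trityloxy)propan-1-ol | COCOc1c(OC)cc(cc1OC)[C@H](O)[C@H](COC(c1ccccc1)(c1ccccc1)c1ccccc1)Oc1c(B2OC(C)(C)C(C)(C)O2)cc(/C=C/c2cc(OCOC)cc(OCOC)c2)cc1OCOC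
F2 | step 17 | (1S,2S)-1-[3,5-dimethoxy-4-(methoxymethoxy)phenyl]-2-{[(E)-3-hydroxy-3',5,5'-tris(methoxymethoxy)stilben-4-yl]oxy}-3-(trityloxy)propan-1-ol | COCOc1c(OC)cc(cc1OC)[C@H](O)[C@H](COC(c1ccccc1)(c1ccccc1)c1ccccc1)Oc1c(O)cc(/C=C/c2cc(OCOC)cc(OCOC)c2)cc1OCOC
F3 | step 14 | methyl 2-{[(E)-3-bromo-3',5,5'-tris(methoxymethoxy)stilben-4-yl]oxy}-3-[3,5-dimethoxy-4-(methoxymethoxy)phenyl]-3-hydroxypropanoate (racemic syn/anti mixture) | COCOc1c(OC)cc(cc1OC)C(O)C(Oc1c(Br)cc(/C=C/c2cc(OCOC)cc(OCOC)c2)cc1OCOC)C(=O)OC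
F4 | step 14 | methyl 2-{[(E)-3-bromo-3',5,5'-tris(methoxymethoxy)stilben-4-yl]oxy}-3-[3,5-dimethoxy-4-(methoxymethoxy)phenyl]-3-oxopropanoate (racemic, labile at C2) | COCOc1c(OC)cc(cc1OC)C(=O)C(Oc1c(Br)cc(/C=C/c2cc(OCOC)cc(OCOC)c2)cc1OCOC)C(=O)OC
F5 | step 14 | methyl (2R,3S)-2-{[(E)-3-bromo-3',5,5'-tris(methoxymethoxy)stilben-4-yl]oxy}-3-[3,5-dimethoxy-4-(methoxymethoxy)phenyl]-3-hydroxypropanoate | COCOc1c(OC)cc(cc1OC)[C@H](O)[C@@H](Oc1c(Br)cc(/C=C/c2cc(OCOC)cc(OCOC)c2)cc1OCOC)C(=O)OC
F6 | step 2 | 3-bromo-4-hydroxy-5-(methoxymethoxy)benzaldehyde | O=Cc1cc(OCOC)c(O)c(Br)c1
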